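**Plan**

- Retrosynthesis: the 4a,5-diol goes back to a 4a,5-epoxide of a ring A dienone. Ring A is opened at C3=C4 (aldol condensation) and at C2–C3 (alkyllithium plus N-methoxy-N-methylamide), which separates a (3-bromocyclopentyl)methyl unit from a ring B unit. C8–Br goes back to a bromoalkene and a ketone, and C8a–C1 to a Johnson–Claisen rearrangement.
- Enabling feature: quaternary C8a (CH3, C1, C8, C4a) is allylic to the oxygen-bearing C5 through the C4a=C8a alkene of a ring B enone. A ketene acetal on the C5 oxygen can therefore hand C1–C2 to C8a and leave the C4a=C5 alkene that later carries the trans-diol.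
- Forward order: ring B comes from 2-methylcyclohexane-1,3-dione and is taken to bromo amide 17. The cyclopentane comes from (1R,4S)-camphanic acid as bromo iodide 23. The two are joined at C2–C3 and ring A is closed last.
- Stereochemistry: the C5 carbinol is set by oxaziridine hydroxylation and relayed to C8a by the [3,3] shift, to C8 by amide-directed hydrogenation, and to C4a/C5 by epoxidation anti to the C8a methyl followed by anti opening. C1′ comes from the chiral pool; C3′ is set by CBS reduction and SN2 inversion.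
- Numbering: decalin as naphthalen-2(1H)-one, cyclopentyl carbons primed; α is the face of the C8a methyl group.

Key step: step 5

Assumption: step 3 is written for the oxaziridine enantiomer that gives the (S)-carbinol.
Assumption: (1R,4S)-camphanic acid (the lactone acid of the (1S,3R)-camphoric acid series) and tributyl[(methoxymethoxy)methyl]stannane are purchased.

**Route**

Step 1
Reactants: 1 2-methylcyclohexane-1,3-dione
Product: 2 2-methyl-3-(2-methylpropoxy)cyclohex-2-en-1-one
Conditions: i-BuOH, p-TsOH·H2O (cat.), toluene, reflux, Dean–Stark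
Reagents that add atoms: 2-methylpropan-1-ol, CC(C)CO
Why: Acid-catalysed enol ether formation from the symmetrical cyclic 1,3-dione with azeotropic removal of water gives the vinylogous ester without any regiochemical question.

Step 2
Reactants: 2 2-methyl-3-(2-methylpropoxy)cyclohex-2-en-1-one
Product: 4 (±)-2,6-dimethyl-3-(2-methylpropoxy)cyclohex-2-en-1-one, via lithium enolate 3 (not isolated)
Conditions: LiN(i-Pr)2, THF, −78 °C; MeI, −78 to 0 °C
Reagents that add atoms: iodomethane, CI
Why: Kinetic deprotonation of a vinylogous ester occurs at the α′ carbon and the cross-conjugated enolate is C-methylated (Stork–Danheiser α′-alkylation); the new centre is racemic and is erased in step 3.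

Step 3
Reactants: 4 (±)-2,6-dimethyl-3-(2-methylpropoxy)cyclohex-2-en-1-one
Product: 6 (6S)-6-hydroxy-2,6-dimethyl-3-(2-methylpropoxy)cyclohex-2-en-1-one, via sodium enolate 5 (not isolated)
Conditions: NaN(SiMe3)2, THF, −78 °C; [(8,8-dichlorocamphoryl)sulfonyl]oxaziridine, its enantiomer chosen for (S)-6, −78 °C; aq NH4Cl
Reagents that add atoms: [(8,8-dichlorocamphoryl)sulfonyl]oxaziridine (the SMILES omits its configuration), CC1(C)C2CCC13CS(=O)(=O)N4OC34C2(Cl)Cl
Why: Asymmetric enolate hydroxylation with an enantiopure N-sulfonyloxaziridine transfers oxygen to one face of the planar tetrasubstituted enolate, which resembles the 2-methyl-1-tetralone enolate for which this reagent class is most selective, and so sets the tertiary carbinol; enantiomeric purity should be raised by crystallisation if needed.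

Step 4
Reactants: 6 (6S)-6-hydroxy-2,6-dimethyl-3-(2-methylpropoxy)cyclohex-2-en-1-one
Product: 8 (4S)-4-hydroxy-3-[(methoxymethoxy)methyl]-2,4-dimethylcyclohex-2-en-1-one, via dilithium 1,2-adduct 7 (not isolated)
Conditions: Bu3SnCH2OCH2OCH3, n-BuLi, THF, −78 °C (2.5 equiv of the lithium reagent); add 6, −78 to −20 °C; then 1 M HCl, THF, 0 °C to rt
Reagents that add atoms: tributyl[(methoxymethoxy)methyl]stannane, CCCC[Sn](CCCC)(CCCC)COCOC
Why: The α-alkoxymethyllithium from tin–lithium exchange adds 1,2 to the vinylogous ester carbonyl (one equivalent is consumed by the hydroxyl), and dilute acid then hydrolyses the enol ether with carbonyl transposition (Stork–Danheiser sequence) without touching the carbinol centre or the MOM ether.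

Step 5
Reactants: 8 (4S)-4-hydroxy-3-[(methoxymethoxy)methyl]-2,4-dimethylcyclohex-2-en-1-one; 9 triethyl orthoacetate
Product: 12 ethyl 2-[(1S)-2-[(methoxymethoxy)methyl]-1,3-dimethyl-6-oxocyclohex-2-en-1-yl]acetate, via mixed orthoester 10 (not isolated), via ketene acetal 11 (not isolated)
Conditions: MeC(OEt)3 (neat, excess), EtCO2H (cat.), 140–150 °C, EtOH distilled off
Reagents that add atoms: triethyl orthoacetate (9), CC(OCC)(OCC)OCC
Why: Weak-acid catalysis exchanges one ethoxy group of 9 for the C5 oxygen (10), loss of ethanol gives the mixed ketene acetal 11, and this allyl vinyl ether undergoes a concerted, chair-like [3,3] shift in which C5–O breaks while C8a–C1 forms, so that the alkene moves from C4a=C8a to C4a=C5 and C2 appears as the ethyl ester. The closest known reaction type is the Johnson–Claisen (orthoester Claisen) rearrangement of cyclohex-2-en-1-ols that creates a quaternary ring carbon with 1,3-transfer of the carbinol configuration. No ring is closed in this step. The single new stereocentre, C8a, is controlled by the C5 carbinol: the ketene acetal hangs from the β oxygen and can reach C8a only on that face, so the acetate arm is delivered β and the methyl group ends α, while the C5 centre is consumed. The step needs face selectivity at C8a and survival of the tertiary allylic alcohol up to the rearrangement; the first is secured by the intramolecular suprafacial delivery and the second by the conjugated C8 carbonyl, which makes ionisation at C5 unfavourable, together with the weak acid. Distilling off ethanol drives the slow exchange at the hindered hydroxyl, and the fully substituted enone α-carbon, which intermolecular alkylation reaches poorly, is reached here by a concerted intramolecular shift.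

Step 6
Reactants: 12 ethyl 2-[(1S)-2-[(methoxymethoxy)methyl]-1,3-dimethyl-6-oxocyclohex-2-en-1-yl]acetate
Product: 13 N-methoxy-2-[(1S)-2-[(methoxymethoxy)methyl]-1,3-dimethyl-6-oxocyclohex-2-en-1-yl]-N-methylacetamide
Conditions: MeNH(OMe)·HCl, i-PrMgCl, THF, −20 °C (amide preformed); add 12, −20 to 0 °C
Reagents that add atoms: N,O-dimethylhydroxylamine hydrochloride, CNOC.Cl
Why: Aminolysis of the ester by the chloromagnesium amide (Weinreb amide formation) runs at low temperature, while the hindered α-quaternary ketone is at most reversibly enolised by this weakly nucleophilic base.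

Step 7
Reactants: 13 N-methoxy-2-[(1S)-2-[(methoxymethoxy)methyl]-1,3-dimethyl-6-oxocyclohex-2-en-1-yl]-N-methylacetamide
Product: 15 (6S)-6-{2-[methoxy(methyl)amino]-2-oxoethyl}-5-[(methoxymethoxy)methyl]-4,6-dimethylcyclohexa-1,4-dien-1-yl trifluoromethanesulfonate, via potassium enolate 14 (not isolated)
Conditions: KN(SiMe3)2, THF, −78 °C; PhNTf2, −78 to 0 °C
Reagents that add atoms: N-phenylbis(trifluoromethanesulfonimide), O=S(=O)(N(c1ccccc1)S(=O)(=O)C(F)(F)F)C(F)(F)F
Why: Because C8a is quaternary the ketone can enolise only towards C7, so a single potassium enolate forms and is O-sulfonylated (enol triflate formation).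

Step 8
Reactants: 15 (6S)-6-{2-[methoxy(methyl)amino]-2-oxoethyl}-5-[(methoxymethoxy)methyl]-4,6-dimethylcyclohexa-1,4-dien-1-yl trifluoromethanesulfonate
Product: 16 2-[(1S)-2-bromo-6-[(methoxymethoxy)methyl]-1,5-dimethylcyclohexa-2,5-dien-1-yl]-N-methoxy-N-methylacetamide
Conditions: Ni(cod)2 (10 mol %), LiBr, DMA/THF, rt
Reagents that add atoms: lithium bromide, [Li+].[Br-]
Why: Zerovalent nickel inserts into the alkenyl C–O bond, the triflate on nickel is exchanged for bromide and C–Br reductive elimination releases the bromoalkene (nickel-catalysed conversion of cyclic enol triflates into alkenyl halides), under conditions that amides and ethers tolerate.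

Step 9
Reactants: 16 2-[(1S)-2-bromo-6-[(methoxymethoxy)methyl]-1,5-dimethylcyclohexa-2,5-dien-1-yl]-N-methoxy-N-methylacetamide
Product: 17 2-[(1S,2S)-2-bromo-6-[(methoxymethoxy)methyl]-1,5-dimethylcyclohex-5-en-1-yl]-N-methoxy-N-methylacetamide
Conditions: [Ir(cod)(PCy3)(py)]PF6 (5 mol %), H2 (1 atm), CH2Cl2, 0 °C to rt
Reagents that add atoms: none
Why: Proposed new method: the cationic iridium dihydride formed from the precatalyst should bind the carbonyl oxygen of the β-oriented acetamide arm and the adjacent C7=C8 alkene on the same face, so that both hydrogens arrive on the β face and bromine is left α at the new stereocentre C8, while the C–Br bond should survive because the coordinatively saturated trivalent iridium hydride has no ready path to oxidative addition and the tetrasubstituted C4a=C5 alkene inserts far more slowly; the closest known reaction types are the amide-directed hydrogenation of trisubstituted cycloalkenes with this catalyst and iridium-catalysed hydrogenations of fluoroalkenes that keep the halogen.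

Step 10
Reactants: 18 (1R,4S)-4,7,7-trimethyl-3-oxo-2-oxabicyclo[2.2.1]heptane-1-carboxylic acid [(1R,4S)-camphanic acid]
Product: 19 (1R,3S)-1,3-bis(hydroxymethyl)-2,2,3-trimethylcyclopentan-1-ol
Conditions: LiAlH4, THF, 0 °C to reflux; aqueous NaOH work-up
Reagents that add atoms: none
Why: Hydride reduction of both the carboxylic acid and the lactone gives the triol without touching either stereocentre, so the quaternary carbon that becomes C1′ is taken over from the chiral pool.

Step 11
Reactants: 19 (1R,3S)-1,3-bis(hydroxymethyl)-2,2,3-trimethylcyclopentan-1-ol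
Product: 20 (3S)-3-(hydroxymethyl)-2,2,3-trimethylcyclopentan-1-one
Conditions: NaIO4, THF/H2O, 0 °C to rt
Reagents that add atoms: none
Why: Periodate glycol cleavage acts only on the vicinal diol (tertiary carbinol and its hydroxymethyl group) and gives the ketone plus formaldehyde, leaving the isolated neopentyl alcohol untouched.

Step 12
Reactants: 20 (3S)-3-(hydroxymethyl)-2,2,3-trimethylcyclopentan-1-one
Product: 21 (3S)-3-(iodomethyl)-2,2,3-trimethylcyclopentan-1-one
Conditions: I2, PPh3, imidazole, toluene, 80 °C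
Reagents that add atoms: iodine, II
Why: Phosphonium activation of the primary alcohol and displacement by iodide (Garegg–Samuelsson iodination, an Appel-type reaction) is known to work on neopentyl alcohols on heating without skeletal change.

Step 13
Reactants: 21 (3S)-3-(iodomethyl)-2,2,3-trimethylcyclopentan-1-one
Product: 22 (1S,3S)-3-(iodomethyl)-2,2,3-trimethylcyclopentan-1-ol
Conditions: (R)-2-methyl-CBS-oxazaborolidine (20 mol %), BH3·SMe2, THF, −20 °C; MeOH
Reagents that add atoms: none
Why: Corey–Bakshi–Shibata reduction distinguishes the quaternary α-carbon from the α-methylene of the cyclopentanone, so the (R)-catalyst should give the (1S)-alcohol (hydroxyl cis to the C3 methyl, trans to the iodomethyl group) under catalyst control, independent of the remote quaternary centre.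

Step 14
Reactants: 22 (1S,3S)-3-(iodomethyl)-2,2,3-trimethylcyclopentan-1-ol
Product: 23 (1S,3R)-3-bromo-1-(iodomethyl)-1,2,2-trimethylcyclopentane
Conditions: CBr4, PPh3, CH2Cl2, 0 to 40 °C
Reagents that add atoms: tetrabromomethane, BrC(Br)(Br)Br
Why: Appel bromination converts the alcohol into an alkoxyphosphonium ion that bromide displaces from the rear (SN2 inversion), a known reaction type on hindered secondary cycloalkanols, which places bromine cis to the iodomethyl group while the neopentyl iodide is inert to bromide.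

Step 15
Reactants: 23 (1S,3R)-3-bromo-1-(iodomethyl)-1,2,2-trimethylcyclopentane; 17 2-[(1S,2S)-2-bromo-6-[(methoxymethoxy)methyl]-1,5-dimethylcyclohex-5-en-1-yl]-N-methoxy-N-methylacetamide
Product: 26 1-[(1S,2S)-2-bromo-6-[(methoxymethoxy)methyl]-1,5-dimethylcyclohex-5-en-1-yl]-3-[(1R,3R)-3-bromo-1,2,2-trimethylcyclopentyl]propan-2-one, via alkyllithium 24 (not isolated), via tetrahedral lithium adduct 25 (not isolated)
Conditions: 23, t-BuLi (2.0 equiv), Et2O/pentane, −78 °C; then 17 in Et2O, −78 °C; aq NH4Cl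
Reagents that add atoms: none
Why: Iodine–lithium exchange of a primary iodide at −78 °C is much faster than any reaction of the hindered secondary bromides (the bromide in 24 is cis to the carbanion arm and cannot be displaced intramolecularly), and the alkyllithium adds once to the amide because the chelated adduct 25 persists until quench (Weinreb ketone synthesis), forming C2–C3.

Step 16
Reactants: 26 1-[(1S,2S)-2-bromo-6-[(methoxymethoxy)methyl]-1,5-dimethylcyclohex-5-en-1-yl]-3-[(1R,3R)-3-bromo-1,2,2-trimethylcyclopentyl]propan-2-one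
Product: 27 1-[(1S,2S)-2-bromo-6-(hydroxymethyl)-1,5-dimethylcyclohex-5-en-1-yl]-3-[(1R,3R)-3-bromo-1,2,2-trimethylcyclopentyl]propan-2-one
Conditions: MgBr2·OEt2, n-BuSH, Et2O, rt
Reagents that add atoms: none
Why: The Lewis acid activates the acetal oxygen and the thiol traps the methoxymethyl cation (Lewis acid–thiol cleavage of MOM ethers), a non-protic method that spares the ketone, the tetrasubstituted alkene and both alkyl bromides.

Step 17
Reactants: 27 1-[(1S,2S)-2-bromo-6-(hydroxymethyl)-1,5-dimethylcyclohex-5-en-1-yl]-3-[(1R,3R)-3-bromo-1,2,2-trimethylcyclopentyl]propan-2-one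
Product: 28 (5S,6S)-5-bromo-6-{3-[(1R,3R)-3-bromo-1,2,2-trimethylcyclopentyl]-2-oxopropyl}-2,6-dimethylcyclohex-1-ene-1-carbaldehyde
Conditions: Dess–Martin periodinane, NaHCO3, CH2Cl2, 0 °C to rt
Reagents that add atoms: none
Why: Dess–Martin oxidation converts the primary allylic alcohol into the enal under buffered conditions that do not enolise the γ-bromo ketone.

Step 18
Reactants: 28 (5S,6S)-5-bromo-6-{3-[(1R,3R)-3-bromo-1,2,2-trimethylcyclopentyl]-2-oxopropyl}-2,6-dimethylcyclohex-1-ene-1-carbaldehyde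
Product: 30 (8S,8aS)-8-bromo-3-[(1R,3R)-3-bromo-1,2,2-trimethylcyclopentyl]-5,8a-dimethyl-6,7,8,8a-tetrahydronaphthalen-2(1H)-one, via aldol 29 (not isolated)
Conditions: p-TsOH·H2O (cat.), toluene, 70 °C
Reagents that add atoms: none
Why: In this acid-catalysed intramolecular aldol condensation only the C3 enol can reach the aldehyde through a six-membered transition state (the C1 enol would close a four-membered ring), the adduct 29 dehydrates to the conjugated dienone and closes ring A, and acid is chosen because an enolate of this γ-bromo ketone could close a cyclopropane.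

Step 19
Reactants: 30 (8S,8aS)-8-bromo-3-[(1R,3R)-3-bromo-1,2,2-trimethylcyclopentyl]-5,8a-dimethyl-6,7,8,8a-tetrahydronaphthalen-2(1H)-one
Product: 31 (4aR,5S,8S,8aS)-8-bromo-3-[(1R,3R)-3-bromo-1,2,2-trimethylcyclopentyl]-4a,5-epoxy-5,8a-dimethyl-4a,5,6,7,8,8a-hexahydronaphthalen-2(1H)-one (β-epoxide)
Conditions: mCPBA, NaHCO3, CH2Cl2, 0 °C
Reagents that add atoms: 3-chloroperoxybenzoic acid, OOC(=O)c1cccc(Cl)c1
Why: Prilezhaev epoxidation of a linear dienone takes place at the electron-richer tetrasubstituted γ,δ-alkene C4a=C5, and the peracid approaches the β face because the angular C8a methyl group shields the α face, which sets C4a.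

Step 20
Reactants: 31 (4aR,5S,8S,8aS)-8-bromo-3-[(1R,3R)-3-bromo-1,2,2-trimethylcyclopentyl]-4a,5-epoxy-5,8a-dimethyl-4a,5,6,7,8,8a-hexahydronaphthalen-2(1H)-one
Product: 32 (4aR,5R,8S,8aS)-8-bromo-3-[(1R,3R)-3-bromo-1,2,2-trimethylcyclopentyl]-4a,5-dihydroxy-5,8a-dimethyl-4a,5,6,7,8,8a-hexahydronaphthalen-2(1H)-one (target)
Conditions: HClO4 (cat.), THF/H2O, 0 °C to rt
Reagents that add atoms: water, O
Why: Acid-catalysed epoxide hydrolysis opens the ring at C5, the tertiary carbon that is not conjugated to the carbonyl, by backside attack of water in the trans-diaxial (Fürst–Plattner) sense, which gives the 4a-β,5-α diol with the C5 methyl β.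

**Compound list**

1 | 2-methylcyclohexane-1,3-dione | CC1C(=O)CCCC1=O | starting material
2 | 2-methyl-3-(2-methylpropoxy)cyclohex-2-en-1-one | CC(C)COC1=C(C)C(=O)CCC1 | intermediate
3 | lithium 6-methyl-5-(2-methylpropoxy)cyclohexa-1,5-dien-1-olate | CC(C)COC1=C(C)C(O[Li])=CCC1 | intermediate (not isolated)
4 | (±)-2,6-dimethyl-3-(2-methylpropoxy)cyclohex-2-en-1-one (racemic) | CC(C)COC1=C(C)C(=O)C(C)CC1 | intermediate
5 | sodium 2,6-dimethyl-5-(2-methylpropoxy)cyclohexa-1,5-dien-1-olate | CC(C)COC1=C(C)C(O[Na])=C(C)CC1 | intermediate (not isolated)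
6 | (6S)-6-hydroxy-2,6-dimethyl-3-(2-methylpropoxy)cyclohex-2-en-1-one | CC(C)COC1=C(C)C(=O)[C@@](C)(O)CC1 | intermediate
7 | dilithium dialkoxide of (1S)-2-[(methoxymethoxy)methyl]-1,3-dimethyl-4-(2-methylpropoxy)cyclohex-3-ene-1,2-diol (both C2 epimers) | CC(C)COC1=C(C)C(O[Li])(COCOC)[C@@](C)(O[Li])CC1 | intermediate (not isolated)
8 | (4S)-4-hydroxy-3-[(methoxymethoxy)methyl]-2,4-dimethylcyclohex-2-en-1-one | O=C1CC[C@](C)(O)C(COCOC)=C1C | intermediate
9 | triethyl orthoacetate | CC(OCC)(OCC)OCC | starting material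
10 | (4S)-4-(1,1-diethoxyethoxy)-3-[(methoxymethoxy)methyl]-2,4-dimethylcyclohex-2-en-1-one | O=C1CC[C@](C)(OC(C)(OCC)OCC)C(COCOC)=C1C | intermediate (not isolated)
11 | (4S)-4-[(1-ethoxyethenyl)oxy]-3-[(methoxymethoxy)methyl]-2,4-dimethylcyclohex-2-en-1-one | O=C1CC[C@](C)(OC(=C)OCC)C(COCOC)=C1C | intermediate (not isolated)
12 | ethyl 2-[(1S)-2-[(methoxymethoxy)methyl]-1,3-dimethyl-6-oxocyclohex-2-en-1-yl]acetate | O=C1CCC(C)=C(COCOC)[C@]1(C)CC(=O)OCC | intermediate
13 | N-methoxy-2-[(1S)-2-[(methoxymethoxy)methyl]-1,3-dimethyl-6-oxocyclohex-2-en-1-yl]-N-methylacetamide | O=C1CCC(C)=C(COCOC)[C@]1(C)CC(=O)N(C)OC | intermediate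
14 | potassium (6S)-6-{2-[methoxy(methyl)amino]-2-oxoethyl}-5-[(methoxymethoxy)methyl]-4,6-dimethylcyclohexa-1,4-dien-1-olate | [K]OC1=CCC(C)=C(COCOC)[C@]1(C)CC(=O)N(C)OC | intermediate (not isolated)
15 | (6S)-6-{2-[methoxy(methyl)amino]-2-oxoethyl}-5-[(methoxymethoxy)methyl]-4,6-dimethylcyclohexa-1,4-dien-1-yl trifluoromethanesulfonate | FC(F)(F)S(=O)(=O)OC1=CCC(C)=C(COCOC)[C@]1(C)CC(=O)N(C)OC | intermediate
16 | 2-[(1S)-2-bromo-6-[(methoxymethoxy)methyl]-1,5-dimethylcyclohexa-2,5-dien-1-yl]-N-methoxy-N-methylacetamide | BrC1=CCC(C)=C(COCOC)[C@]1(C)CC(=O)N(C)OC | intermediate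
17 | 2-[(1S,2S)-2-bromo-6-[(methoxymethoxy)methyl]-1,5-dimethylcyclohex-5-en-1-yl]-N-methoxy-N-methylacetamide | Br[C@H]1CCC(C)=C(COCOC)[C@]1(C)CC(=O)N(C)OC | intermediate
18 | (1R,4S)-4,7,7-trimethyl-3-oxo-2-oxabicyclo[2.2.1]heptane-1-carboxylic acid | CC1(C)[C@]2(C(=O)O)OC(=O)[C@@]1(C)CC2 | starting material
19 | (1R,3S)-1,3-bis(hydroxymethyl)-2,2,3-trimethylcyclopentan-1-ol | CC1(C)[C@](CO)(O)CC[C@]1(C)CO | intermediate
20 | (3S)-3-(hydroxymethyl)-2,2,3-trimethylcyclopentan-1-one | CC1(C)C(=O)CC[C@]1(C)CO | intermediate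
21 | (3S)-3-(iodomethyl)-2,2,3-trimethylcyclopentan-1-one | CC1(C)C(=O)CC[C@]1(C)CI | intermediate
22 | (1S,3S)-3-(iodomethyl)-2,2,3-trimethylcyclopentan-1-ol | CC1(C)[C@@H](O)CC[C@]1(C)CI | intermediate
23 | (1S,3R)-3-bromo-1-(iodomethyl)-1,2,2-trimethylcyclopentane | CC1(C)[C@H](Br)CC[C@]1(C)CI | intermediate
24 | {[(1S,3R)-3-bromo-1,2,2-trimethylcyclopentyl]methyl}lithium | CC1(C)[C@H](Br)CC[C@]1(C)C[Li] | intermediate (not isolated)
25 | lithium 1-[(1S,2S)-2-bromo-6-[(methoxymethoxy)methyl]-1,5-dimethylcyclohex-5-en-1-yl]-3-[(1R,3R)-3-bromo-1,2,2-trimethylcyclopentyl]-2-[methoxy(methyl)amino]propan-2-olate | CC1(C)[C@H](Br)CC[C@]1(C)CC(O[Li])(N(C)OC)C[C@]1(C)[C@@H](Br)CCC(C)=C1COCOC | intermediate (not isolated)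
26 | 1-[(1S,2S)-2-bromo-6-[(methoxymethoxy)methyl]-1,5-dimethylcyclohex-5-en-1-yl]-3-[(1R,3R)-3-bromo-1,2,2-trimethylcyclopentyl]propan-2-one | CC1(C)[C@H](Br)CC[C@]1(C)CC(=O)C[C@]1(C)[C@@H](Br)CCC(C)=C1COCOC | intermediate
27 | 1-[(1S,2S)-2-bromo-6-(hydroxymethyl)-1,5-dimethylcyclohex-5-en-1-yl]-3-[(1R,3R)-3-bromo-1,2,2-trimethylcyclopentyl]propan-2-one | CC1(C)[C@H](Br)CC[C@]1(C)CC(=O)C[C@]1(C)[C@@H](Br)CCC(C)=C1CO | intermediate
28 | (5S,6S)-5-bromo-6-{3-[(1R,3R)-3-bromo-1,2,2-trimethylcyclopentyl]-2-oxopropyl}-2,6-dimethylcyclohex-1-ene-1-carbaldehyde | CC1(C)[C@H](Br)CC[C@]1(C)CC(=O)C[C@]1(C)[C@@H](Br)CCC(C)=C1C=O | intermediate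
29 | (8S,8aS)-8-bromo-3-[(1R,3R)-3-bromo-1,2,2-trimethylcyclopentyl]-4-hydroxy-5,8a-dimethyl-3,4,6,7,8,8a-hexahydronaphthalen-2(1H)-one (C3/C4 epimers) | CC1(C)[C@H](Br)CC[C@]1(C)C1C(O)C2=C(C)CC[C@H](Br)[C@@]2(C)CC1=O | intermediate (not isolated)
30 | (8S,8aS)-8-bromo-3-[(1R,3R)-3-bromo-1,2,2-trimethylcyclopentyl]-5,8a-dimethyl-6,7,8,8a-tetrahydronaphthalen-2(1H)-one | CC1(C)[C@H](Br)CC[C@]1(C)C1=CC2=C(C)CC[C@H](Br)[C@@]2(C)CC1=O | intermediate
31 | (4aR,5S,8S,8aS)-8-bromo-3-[(1R,3R)-3-bromo-1,2,2-trimethylcyclopentyl]-4a,5-epoxy-5,8a-dimethyl-4a,5,6,7,8,8a-hexahydronaphthalen-2(1H)-one | CC1(C)[C@H](Br)CC[C@]1(C)C1=C[C@@]23O[C@@]3(C)CC[C@H](Br)[C@@]2(C)CC1=O | intermediate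
32 | (4aR,5R,8S,8aS)-8-bromo-3-[(1R,3R)-3-bromo-1,2,2-trimethylcyclopentyl]-4a,5-dihydroxy-5,8a-dimethyl-4a,5,6,7,8,8a-hexahydronaphthalen-2(1H)-one | CC1(C)[C@H](Br)CC[C@]1(C)C1=C[C@]2(O)[C@](C)(O)CC[C@H](Br)[C@@]2(C)CC1=O | target

**Step count and risks**

Total step count: 20. Longest linear sequence: 15 steps (steps 1–9 and 15–20, from 2-methylcyclohexane-1,3-dione); the cyclopentane branch is 5 steps (10–14) and joins at step 15.

Steps most likely to fail:

1. Step 9 (proposed new method). The hindered bromoalkene may fail to coordinate and insert, the C–Br bond may be hydrogenolysed, or the tetrasubstituted alkene may be reduced as well. Fallback with known chemistry, setting out from ketone 13 and replacing steps 7–9: reduction with BH3·SMe2 and (S)-2-methyl-CBS-oxazaborolidine, which treats the quaternary C8a side as the large group, should give the 8β-alcohol 2-[(1S,2R)-2-hydroxy-6-[(methoxymethoxy)methyl]-1,5-dimethylcyclohex-5-en-1-yl]-N-methoxy-N-methylacetamide F1. Appel bromination (CBr4, PPh3, CH2Cl2) with inversion then puts bromine on the α face and comes back to the route at 17. The alcohol is used at once so that lactonisation onto the amide does not intervene.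

2. Step 5. Exchange of the orthoester at the hindered tertiary hydroxyl may be too slow, so that dehydration overtakes rearrangement. Fallback, setting out from alcohol 8: acetylation (Ac2O, DMAP, Et3N) gives (1S)-2-[(methoxymethoxy)methyl]-1,3-dimethyl-4-oxocyclohex-2-en-1-yl acetate F2. LiN(i-Pr)2 (2.2 equiv) and Me3SiCl in THF at −78 °C silylate both the ketone (towards C7) and the acetate to give trimethyl{[(4S)-5-[(methoxymethoxy)methyl]-4,6-dimethyl-4-({1-[(trimethylsilyl)oxy]ethenyl}oxy)cyclohexa-1,5-dien-1-yl]oxy}silane F3. On warming this undergoes the Ireland–Claisen rearrangement, with the same suprafacial delivery to C8a, to trimethylsilyl 2-[(1S)-2-[(methoxymethoxy)methyl]-1,3-dimethyl-6-[(trimethylsilyl)oxy]cyclohexa-2,5-dien-1-yl]acetate F4. Aqueous work-up gives 2-[(1S)-2-[(methoxymethoxy)methyl]-1,3-dimethyl-6-oxocyclohex-2-en-1-yl]acetic acid F5, and esterification (EtI, K2CO3, DMF) comes back to the route at 12.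

3. Step 14. Elimination to the cyclopentene may outrun backside displacement at the carbon next to the quaternary centre. Fallback, setting out from keto alcohol 20 and moving the C–Br bond formation from substitution to hydrogenation of a bromoalkene:
   - silylation (t-BuPh2SiCl, imidazole, DMF) gives (3S)-3-{[(tert-butyldiphenylsilyl)oxy]methyl}-2,2,3-trimethylcyclopentan-1-one F6;
   - KN(SiMe3)2/PhNTf2 gives (4S)-4-{[(tert-butyldiphenylsilyl)oxy]methyl}-4,5,5-trimethylcyclopent-1-en-1-yl trifluoromethanesulfonate F7;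
   - Ni(cod)2/LiBr gives {[(1S)-3-bromo-1,2,2-trimethylcyclopent-3-en-1-yl]methoxy}(tert-butyl)diphenylsilane F8;
   - hydrogen-atom-transfer hydrogenation (Mn(dpm)3, PhSiH3, t-BuOOH, i-PrOH, rt), a radical hydrogenation known to keep the halogen of bromoalkenes, should deliver hydrogen to C3′ anti to the siloxymethyl group and give {[(1S,3R)-3-bromo-1,2,2-trimethylcyclopentyl]methoxy}(tert-butyl)diphenylsilane F9, with any C3′ epimer removed by chromatography;
   - Bu4NF in THF gives [(1S,3R)-3-bromo-1,2,2-trimethylcyclopentyl]methanol F10;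
   - I2/PPh3/imidazole comes back to the route at 23.

**Further compounds**

F1 | step 9 | 2-[(1S,2R)-2-hydroxy-6-[(methoxymethoxy)methyl]-1,5-dimethylcyclohex-5-en-1-yl]-N-methoxy-N-methylacetamide | O[C@@H]1CCC(C)=C(COCOC)[C@]1(C)CC(=O)N(C)OC
F2 | step 5 | (1S)-2-[(methoxymethoxy)methyl]-1,3-dimethyl-4-oxocyclohex-2-en-1-yl acetate | O=C1CC[C@](C)(OC(C)=O)C(COCOC)=C1C
F3 | step 5 | trimethyl{[(4S)-5-[(methoxymethoxy)methyl]-4,6-dimethyl-4-({1-[(trimethylsilyl)oxy]ethenyl}oxy)cyclohexa-1,5-dien-1-yl]oxy}silane | C=C(O[Si](C)(C)C)O[C@@]1(C)CC=C(O[Si](C)(C)C)C(C)=C1COCOC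
F4 | step 5 | trimethylsilyl 2-[(1S)-2-[(methoxymethoxy)methyl]-1,3-dimethyl-6-[(trimethylsilyl)oxy]cyclohexa-2,5-dien-1-yl]acetate | C[Si](C)(C)OC(=O)C[C@]1(C)C(O[Si](C)(C)C)=CCC(C)=C1COCOC
F5 | step 5 | 2-[(1S)-2-[(methoxymethoxy)methyl]-1,3-dimethyl-6-oxocyclohex-2-en-1-yl]acetic acid | O=C1CCC(C)=C(COCOC)[C@]1(C)CC(=O)O
F6 | step 14 | (3S)-3-{[(tert-butyldiphenylsilyl)oxy]methyl}-2,2,3-trimethylcyclopentan-1-one | CC1(C)C(=O)CC[C@]1(C)CO[Si](c1ccccc1)(c1ccccc1)C(C)(C)C
F7 | step 14 | (4S)-4-{[(tert-butyldiphenylsilyl)oxy]methyl}-4,5,5-trimethylcyclopent-1-en-1-yl trifluoromethanesulfonate | CC1(C)C(OS(=O)(=O)C(F)(F)F)=CC[C@]1(C)CO[Si](c1ccccc1)(c1ccccc1)C(C)(C)C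
F8 | step 14 | {[(1S)-3-bromo-1,2,2-trimethylcyclopent-3-en-1-yl]methoxy}(tert-butyl)diphenylsilane | CC1(C)C(Br)=CC[C@]1(C)CO[Si](c1ccccc1)(c1ccccc1)C(C)(C)C
F9 | step 14 | {[(1S,3R)-3-bromo-1,2,2-trimethylcyclopentyl]methoxy}(tert-butyl)diphenylsilane | CC1(C)[C@H](Br)CC[C@]1(C)CO[Si](c1ccccc1)(c1ccccc1)C(C)(C)C
F10 | step 14 | [(1S,3R)-3-bromo-1,2,2-trimethylcyclopentyl]methanol | CC1(C)[C@H](Br)CC[C@]1(C)CO
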